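The route rests on cutting ring C (C1, C10, C9, C11, C12, C13) at C11–C12 and C1–C13. C13 is flanked by the C12 ketone and the C16 lactone carbonyl, hence a malonate carbon, and C1 is the δ-carbon of the ring D lactone carbonyl through C3=C4. The key step therefore joins a Δ1,3-dienoate lactone bearing a C9 CH2CO2tBu arm with a prochiral 2-(2,2-dimethoxyethyl)malonate in one pot: intermolecular 1,6-Michael addition, then Dieckmann closure. It should form both bonds, ring C and the C1 and C13 stereocentres under control of the Wieland–Miescher-type decalin; the extra C11 ester is lost later as CO2.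

Key step: step 20

Remark: decalin atoms carry clerodane locants (ring A = C1–C5/C10, ring B = C5–C10, C11 on C9, C17 = 8-methyl, C18 on C4, C19 on C5, C20 = 9-methyl, then C12–C16); α is the face of C19/C20, β that of H-10; ring D = 18,19-lactone, ring E = 16,15-lactone.

Step 1
Reactants: 1 cyclohexane-1,3-dione; 2 allyl bromide
Product: 3 2-allylcyclohexane-1,3-dione
Conditions: KOH, H2O, Cu powder (cat.), rt
Reagents that add atoms: none
Why: C-allylation of the cyclic 1,3-diketone enolate, which in water is alkylated mainly on carbon.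

Step 2
Reactants: 3 2-allylcyclohexane-1,3-dione; 4 ethyl vinyl ketone
Product: 6 (S)-8a-allyl-5-methyl-3,4,8,8a-tetrahydronaphthalene-1,6(2H,7H)-dione, via triketone 5 (not isolated)
Conditions: Et3N (cat.), neat, rt; then D-phenylalanine (1 equiv), (1R)-(−)-camphorsulfonic acid (0.5 equiv), DMF, rt → 70 °C
Reagents that add atoms: none
Why: Michael addition followed by an amino-acid-mediated, enantiogroup-selective aldol condensation (Hajos–Parrish-type Robinson annulation), in which the D-amino acid enamine should select one of the two ring carbonyls and set the quaternary carbon in the sense opposite to the L-series Wieland–Miescher ketone.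

Step 3
Reactants: 6 (S)-8a-allyl-5-methyl enedione
Product: 7 C1 ethylene ketal of 6
Conditions: ethylene glycol, p-TsOH (cat.), 4 Å MS, CH2Cl2, rt
Reagents that add atoms: ethylene glycol, OCCO
Why: Kinetic acetalisation of the saturated ketone, which is far more electrophilic than the conjugated enone carbonyl.

Step 4
Reactants: 7 allyl ketal
Product: 8 (E)-prop-1-enyl ketal
Conditions: RuHCl(CO)(PPh3)3 (5 mol%), toluene, 80 °C
Reagents that add atoms: none
Why: Ru–H-catalysed alkene isomerisation moves the terminal double bond one position to the more substituted propenyl group, while the tetrasubstituted enone alkene does not bind the catalyst.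

Step 5
Reactants: 8 propenyl ketal
Product: 10 (R)-8a'-(hydroxymethyl) enone ketal, via aldehyde 9 (not isolated)
Conditions: O3, pyridine, CH2Cl2/MeOH, −78 °C; Me2S; then NaBH4, −78 → −40 °C
Reagents that add atoms: ozone, [O-][O+]=O
Why: Ozonolysis cleaves the electron-richer propenyl alkene before the electron-poor enone alkene, and borohydride at low temperature should reduce only the aldehyde (aldehyde-over-enone chemoselectivity), leaving C19 as CH2OH.

Step 6
Reactants: 10 hydroxymethyl enone ketal
Product: 11 (R)-8a'-[(tert-butyldimethylsilyloxy)methyl] enone ketal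
Conditions: TBSCl, imidazole, DMF, rt
Reagents that add atoms: tert-butyldimethylsilyl chloride, CC(C)(C)[Si](C)(C)Cl
Why: Silylation of the primary neopentyl alcohol gives a group that survives dissolving metal, enolate, borane and hydride chemistry.

Step 7
Reactants: 11 silyl ether enone; 12 tert-butyl bromoacetate
Product: 14 keto ester (trans-decalin; 10β-H; 5α-CH2OTBS; 9α-Me; 9β-CH2CO2tBu; C4 dioxolane; C8 ketone), via lithium enolate 13 (not isolated)
Conditions: Li (2.1 equiv), NH3(l)/THF, t-BuOH (1 equiv), −78 °C; NH3 evaporated; then 12, THF, −78 → 0 °C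
Reagents that add atoms: none
Why: Birch-type enone reduction protonates C10 axially, anti to the angular CH2OTBS (trans fusion, 10β-H), and the regiospecific enolate should be alkylated on the β-face, anti to the syn-axial C19 group, making C9 quaternary with 9α-Me (reductive alkylation).

Step 8
Reactants: 14 keto ester
Product: 16 enol triflate (C7=C8; 8-OTf), via potassium enolate 15 (not isolated)
Conditions: KHMDS (1.05 equiv), THF, −78 °C; then PhNTf2
Reagents that add atoms: N-phenylbis(trifluoromethanesulfonimide), O=S(=O)(N(c1ccccc1)S(=O)(=O)C(F)(F)F)C(F)(F)F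
Why: The ketone can enolise only toward C7 because C9 is quaternary, the less acidic tert-butyl ester is not deprotonated by one equivalent of base, and the enolate is O-sulfonylated (enol triflate formation).

Step 9
Reactants: 16 enol triflate
Product: 17 alkene (C7=C8; 8-methyl)
Conditions: MeMgBr, Fe(acac)3 (5 mol%), THF/NMP, −30 °C
Reagents that add atoms: methylmagnesium bromide, C[Mg]Br
Why: Iron-catalysed Kumada-type cross-coupling of the enol triflate is faster than Grignard addition to the hindered tert-butyl ester.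

Step 10
Reactants: 17 alkene
Product: 19 C7 ketone (8α-Me; 8β-H), via alkylborane 18 (not isolated)
Conditions: BH3·THF, THF, 0 °C → rt; then NMO (excess), TPAP (5 mol%), 4 Å MS, CH2Cl2, rt
Reagents that add atoms: N-methylmorpholine N-oxide, C[N+]1([O-])CCOCC1
Why: Hydroboration puts boron on the less substituted C7 and hydrogen on C8 from the β-face, anti to the axial C19 and C20 groups (8β-H, equatorial 8α-Me), and N-oxide/perruthenate oxidation of the borane gives the ketone in the same flask (hydroboration–oxidation, Ley–Griffith oxidation).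

Step 11
Reactants: 19 C7 ketone
Product: 20 7α-alcohol
Conditions: L-Selectride, THF, −78 → 0 °C
Reagents that add atoms: none
Why: The α-face of the C7 carbonyl is closed by the syn-axial C19 methylene and C20 methyl, so hydride should arrive from the β-face and give the axial 7α-alcohol (substrate-controlled ketone reduction).

Step 12
Reactants: 20 7α-alcohol
Product: 21 7α-methoxymethyl ether
Conditions: MOMCl, i-Pr2NEt, NaI (cat.), 1,2-dichloroethane, 60 °C
Reagents that add atoms: chloromethyl methyl ether, COCCl
Why: Alkylation with the small, reactive oxocarbenium precursor protects the hindered axial hydroxyl as an acetal that withstands base, fluoride and palladium and falls off in the acid step 21.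

Step 13
Reactants: 21 MOM ether ketal
Product: 22 C4 ketone
Conditions: PPTS (cat.), acetone/H2O, 55 °C
Reagents that add atoms: water, O
Why: Mild acid-catalysed transketalisation/hydrolysis removes the dioxolane while the silyl ether, MOM ether and tert-butyl ester persist.

Step 14
Reactants: 22 C4 ketone
Product: 23 enone (4-oxo; C2=C3)
Conditions: IBX, DMSO/fluorobenzene, 70 °C
Reagents that add atoms: none
Why: IBX dehydrogenation of the only ketone, which can desaturate only toward C3–C2 because C5 is quaternary.

Step 15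
Reactants: 23 enone
Product: 25 dienyl triflate (4-OTf; C3=C4; C1=C2), via potassium dienolate 24 (not isolated)
Conditions: KHMDS (1.1 equiv), THF, −78 °C; then PhNTf2
Reagents that add atoms: N-phenylbis(trifluoromethanesulfonimide), O=S(=O)(N(c1ccccc1)S(=O)(=O)C(F)(F)F)C(F)(F)F
Why: With no α′-hydrogen the base removes the γ-hydrogen at C1, and O-triflation of the linear dienolate gives the 2-triflyloxy-1,3-diene (dienyl triflate formation).

Step 16
Reactants: 25 dienyl triflate
Product: 26 C19 alcohol
Conditions: HF·pyridine, THF/pyridine, 0 °C → rt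
Reagents that add atoms: none
Why: Fluoride-mediated desilylation cleaves the unhindered primary silyl ether, and MOM ether, triflate and tert-butyl ester are stable to it.

Step 17
Reactants: 26 hydroxy dienyl triflate
Product: 27 dienoate lactone (18,19-olide; C1=C2; C3=C4; 7α-OMOM; 9β-CH2CO2tBu)
Conditions: Pd(OAc)2 (10 mol%), dppp, CO (1 atm), Et3N, DMF, 60 °C
Reagents that add atoms: carbon monoxide, [C-]#[O+]
Why: Oxidative addition of Pd(0) to the dienyl triflate, CO insertion and capture of the acyl-palladium by the neighbouring C19 hydroxyl (carbonylative lactonisation) close ring D.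

Step 18
Reactants: 28 malonyl dichloride; 29 4-methoxybenzyl alcohol
Product: 30 bis(4-methoxybenzyl) malonate
Conditions: 29 (2.1 equiv in total), pyridine (2.2 equiv), CH2Cl2, 0 °C → rt
Reagents that add atoms: 4-methoxybenzyl alcohol (second equivalent), COc1ccc(CO)cc1
Why: Each of the two acid chloride groups acylates one molecule of the alcohol, so two equivalents of 29 are consumed and pyridine takes up both equivalents of HCl (double esterification of a diacid chloride).

Step 19
Reactants: 30 bis(4-methoxybenzyl) malonate; 31 2-bromo-1,1-dimethoxyethane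
Product: 32 bis(4-methoxybenzyl) 2-(2,2-dimethoxyethyl)malonate
Conditions: NaH, DMF, 0 °C; then 31, NaI (cat.), 80 °C
Reagents that add atoms: none
Why: SN2 alkylation of the sodium malonate by the bromoacetal with iodide assistance (malonic ester alkylation).

Step 20
Reactants: 27 dienoate lactone; 32 bis(4-methoxybenzyl) 2-(2,2-dimethoxyethyl)malonate
Product: 34 tetracyclic β-keto ester (ring C closed; 1α-H; C13 with axial β-CO2PMB and equatorial CH2CH(OMe)2; C11 CO2tBu as epimers/enol; C3=C4 lactone), via Michael adduct 33 (not isolated)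
Conditions: 32 (1.5 equiv), KOtBu (0.2 equiv), THF, 0 °C → rt; then LiHMDS (3.5 equiv), −78 → −10 °C; AcOH; DBU (0.2 equiv), CH2Cl2, rt
Reagents that add atoms: none
Why: Catalytic tert-butoxide lets the enolate of malonate 32 add to C1, the δ-terminus of the dienoate of 27 (1,6-Michael addition), and LiHMDS then turns adduct 33 into its C11 ester enolate, which acylates one malonate ester (Dieckmann condensation) to form C11–C12 with the β-keto ester enolate as thermodynamic sink; the closest known reaction type is the malonate Michael–Claisen (dimedone-type) annulation. Ring C is closed in the second event by 6-(enolexo)-exo-trig attack of C11 on the ester carbonyl, so the C1–C13 bond is made before the ring exists and escapes the geometric constraint that would force a tethered nucleophile onto the α-face. C1 is set by approach of the malonate to the β-face of the flat diene, anti to the syn-axial C19 methylene and C20 methyl, which gives 1α-H and a trans-diequatorial C1/C10 array that closes to the all-trans chair. C13 is set by which of the two diastereotopic esters is attacked: in the chair-like transition state the larger CH2CH(OMe)2 group should take the equatorial position and the remaining ester the axial one, as in the target. The step needs 1,6- over 1,4-addition, secured because the Michael step is reversible under catalytic base and only the C1 adduct can reach a six-membered Dieckmann transition state, and malonate ester over ring D lactone, secured because C18 is remote from C11. The C11 ester and stereocentre are temporary and leave in step 21, and DBU returns the lactone alkene to conjugation after kinetic protonation.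

Step 21
Reactants: 34 tetracyclic β-keto ester
Product: 36 hydroxy lactol (7α-OH; C11H2; ring E as 15-hydroxy-16,15-lactone; C15 epimers), via keto acid 35 (not isolated)
Conditions: TFA/H2O (9:1), CH2Cl2, 0 °C → 40 °C
Reagents that add atoms: water, O
Why: Aqueous acid ionises the acetal and cleaves the PMB ester so that the C16 acid is trapped at once by C15 as the γ-lactol, and it also cleaves the MOM ether and the tert-butyl ester, whose C11 β-keto acid 35 loses CO2 on warming (acidolysis, lactol formation, decarboxylation).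

Step 22
Reactants: 36 hydroxy lactol
Product: 37 diacetate (7α-OAc; 15-OAc)
Conditions: Ac2O, DMAP, pyridine, rt → 40 °C
Reagents that add atoms: acetic anhydride, CC(=O)OC(C)=O
Why: DMAP-catalysed acylation acetylates both the hindered axial 7α-hydroxyl and the lactol hydroxyl.

Step 23
Reactants: 37 diacetate
Product: 38 15-phenylseleno lactone (C15 epimers)
Conditions: PhSeH, BF3·OEt2 (cat.), CH2Cl2, −40 → 0 °C
Reagents that add atoms: benzeneselenol, [SeH]c1ccccc1
Why: The Lewis acid ionises only the acetal-type C15 acetate and the selenol traps the oxocarbenium ion, as in selenoglycoside formation, while the 7α-acetate cannot ionise.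

Step 24
Reactants: 38 phenylseleno lactone
Product: 41 target CNP0308057.1, via selenoxide 39 (not isolated), via enol lactone 40 (not isolated)
Conditions: DMDO (1.1 equiv), acetone/CH2Cl2, −78 °C → rt; then DMDO (2 equiv), 0 °C
Reagents that add atoms: dimethyldioxirane, CC1(C)OO1
Why: Dioxirane oxidises selenium, the selenoxide undergoes syn-elimination toward C14 (the only β-hydrogens), and further dioxirane should epoxidise the electron-rich enol ester alkene on the face flanked by the planar C12 carbonyl and not on that flanked by C1/C2 of ring A, while the electron-poor ring D alkene is inert (selenoxide elimination, dioxirane epoxidation).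

Compound list
1 | cyclohexane-1,3-dione | O=C1CCCC(=O)C1 | starting material
2 | allyl bromide | C=CCBr | starting material
3 | 2-allylcyclohexane-1,3-dione | C=CCC1C(=O)CCCC1=O | intermediate
4 | ethyl vinyl ketone (pent-1-en-3-one) | C=CC(=O)CC | starting material
5 | 2-allyl-2-(3-oxopentyl)cyclohexane-1,3-dione | C=CCC1(CCC(=O)CC)C(=O)CCCC1=O | intermediate
6 | (S)-8a-allyl-5-methyl-3,4,8,8a-tetrahydronaphthalene-1,6(2H,7H)-dione | C=CC[C@@]12CCC(=O)C(C)=C1CCCC2=O | intermediate
7 | (8a'S)-8a'-allyl-5'-methyl-3',4',8',8a'-tetrahydro-2'H-spiro[[1,3]dioxolane-2,1'-naphthalen]-6'(7'H)-one | C=CC[C@@]12CCC(=O)C(C)=C1CCCC23OCCO3 | intermediate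
8 | (8a'S)-5'-methyl-8a'-[(E)-prop-1-enyl] analogue of 7 | C/C=C/[C@@]12CCC(=O)C(C)=C1CCCC23OCCO3 | intermediate
9 | (8a'R)-8a'-carbaldehyde analogue of 7 | O=C[C@@]12CCC(=O)C(C)=C1CCCC23OCCO3 | intermediate
10 | (8a'R)-8a'-(hydroxymethyl) analogue of 7 | OC[C@@]12CCC(=O)C(C)=C1CCCC23OCCO3 | intermediate
11 | (8a'R)-8a'-[(tert-butyldimethylsilyloxy)methyl] analogue of 7 | CC(C)(C)[Si](C)(C)OC[C@@]12CCC(=O)C(C)=C1CCCC23OCCO3 | intermediate
12 | tert-butyl bromoacetate | CC(C)(C)OC(=O)CBr | starting material
13 | lithium C8 enolate (C8=C9) of the trans-fused decalin, 10β-H, 5α-CH2OTBS, C4 dioxolane | [Li+].[O-]C1=C(C)[C@H]2CCCC3(OCCO3)[C@]2(CO[Si](C)(C)C(C)(C)C)CC1 | intermediate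
14 | keto ester: trans-decalin, 10β-H, 5α-CH2OTBS, C4 dioxolane, C8 ketone, 9α-Me, 9β-CH2CO2tBu | CC(C)(C)OC(=O)C[C@@]1(C)C(=O)CC[C@@]2(CO[Si](C)(C)C(C)(C)C)C3(OCCO3)CCC[C@H]12 | intermediate
15 | potassium C8 enolate (C7=C8) of 14 | [K+].[O-]C1=CC[C@@]2(CO[Si](C)(C)C(C)(C)C)C3(OCCO3)CCC[C@@H]2[C@@]1(C)CC(=O)OC(C)(C)C | intermediate
16 | enol triflate: as 14 with C7=C8 and 8-OTf | CC(C)(C)OC(=O)C[C@@]1(C)C(OS(=O)(=O)C(F)(F)F)=CC[C@@]2(CO[Si](C)(C)C(C)(C)C)C3(OCCO3)CCC[C@H]12 | intermediate
17 | alkene: as 14 with C7=C8 and 8-methyl | CC(C)(C)OC(=O)C[C@@]1(C)C(C)=CC[C@@]2(CO[Si](C)(C)C(C)(C)C)C3(OCCO3)CCC[C@H]12 | intermediate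
18 | alkylborane: 7β-BH2, 8α-Me, 8β-H | CC(C)(C)OC(=O)C[C@@]1(C)[C@H](C)[C@@H](B)C[C@@]2(CO[Si](C)(C)C(C)(C)C)C3(OCCO3)CCC[C@H]12 | intermediate
19 | C7 ketone: 8α-Me, 8β-H, otherwise as 14 without the C8 ketone | CC(C)(C)OC(=O)C[C@@]1(C)[C@H](C)C(=O)C[C@@]2(CO[Si](C)(C)C(C)(C)C)C3(OCCO3)CCC[C@H]12 | intermediate
20 | 7α-alcohol (axial OH) of 19 | CC(C)(C)OC(=O)C[C@@]1(C)[C@H](C)[C@H](O)C[C@@]2(CO[Si](C)(C)C(C)(C)C)C3(OCCO3)CCC[C@H]12 | intermediate
21 | 7α-methoxymethyl ether of 20 | CC(C)(C)OC(=O)C[C@@]1(C)[C@H](C)[C@H](OCOC)C[C@@]2(CO[Si](C)(C)C(C)(C)C)C3(OCCO3)CCC[C@H]12 | intermediate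
22 | C4 ketone: 7α-OMOM, 5α-CH2OTBS, 8α-Me, 9α-Me, 9β-CH2CO2tBu, 10β-H | CC(C)(C)OC(=O)C[C@@]1(C)[C@H](C)[C@H](OCOC)C[C@@]2(CO[Si](C)(C)C(C)(C)C)C(=O)CCC[C@H]12 | intermediate
23 | enone: 4-oxo, C2=C3, otherwise as 22 | CC(C)(C)OC(=O)C[C@@]1(C)[C@H](C)[C@H](OCOC)C[C@@]2(CO[Si](C)(C)C(C)(C)C)C(=O)C=CC[C@H]12 | intermediate
24 | potassium dienolate of 23 (C4–O−, C3=C4, C1=C2) | CC(C)(C)OC(=O)C[C@@]1(C)[C@H](C)[C@H](OCOC)C[C@@]2(CO[Si](C)(C)C(C)(C)C)C([O-])=CC=C[C@H]12.[K+] | intermediate
25 | dienyl triflate: 4-OTf, C3=C4, C1=C2, 5α-CH2OTBS | CC(C)(C)OC(=O)C[C@@]1(C)[C@H](C)[C@H](OCOC)C[C@@]2(CO[Si](C)(C)C(C)(C)C)C(OS(=O)(=O)C(F)(F)F)=CC=C[C@H]12 | intermediate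
26 | hydroxy dienyl triflate: as 25 with 5α-CH2OH | CC(C)(C)OC(=O)C[C@@]1(C)[C@H](C)[C@H](OCOC)C[C@@]2(CO)C(OS(=O)(=O)C(F)(F)F)=CC=C[C@H]12 | intermediate
27 | dienoate lactone: 18,19-olide, C1=C2, C3=C4, 7α-OMOM, 8α-Me, 9α-Me, 9β-CH2CO2tBu, 10β-H | COCO[C@@H]1C[C@@]23COC(=O)C2=CC=C[C@@H]3[C@@](C)(CC(=O)OC(C)(C)C)[C@@H]1C | intermediate
28 | malonyl dichloride | O=C(Cl)CC(=O)Cl | starting material
29 | 4-methoxybenzyl alcohol | COc1ccc(CO)cc1 | starting material
30 | bis(4-methoxybenzyl) malonate | COc1ccc(COC(=O)CC(=O)OCc2ccc(OC)cc2)cc1 | intermediate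
31 | 2-bromo-1,1-dimethoxyethane | COC(CBr)OC | starting material
32 | bis(4-methoxybenzyl) 2-(2,2-dimethoxyethyl)malonate | COC(OC)CC(C(=O)OCc1ccc(OC)cc1)C(=O)OCc1ccc(OC)cc1 | intermediate
33 | Michael adduct: malonate carbon on C1 (β, 1α-H), C3=C4 18,19-olide, C11 ester still open | COCO[C@@H]1C[C@@]23COC(=O)C2=CC[C@@H](C(CC(OC)OC)(C(=O)OCc4ccc(OC)cc4)C(=O)OCc4ccc(OC)cc4)[C@@H]3[C@@](C)(CC(=O)OC(C)(C)C)[C@@H]1C | intermediate
34 | tetracyclic β-keto ester: ring C closed, 12-oxo, 11-CO2tBu (epimers/enol), C13 with axial β-CO2PMB and equatorial CH2CH(OMe)2, 1α-H, 7α-OMOM | COCO[C@@H]1C[C@@]23COC(=O)C2=CC[C@@H]2[C@@H]3[C@@](C)(C(C(=O)OC(C)(C)C)C(=O)[C@@]2(C(=O)OCc2ccc(OC)cc2)CC(OC)OC)[C@@H]1C | intermediate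
35 | keto acid: 11-CO2H, 7α-OH, ring E as 15-hydroxy-16,15-lactone | O[C@@H]1C[C@@]23COC(=O)C2=CC[C@@H]2[C@@H]3[C@@](C)(C(C(=O)O)C(=O)[C@]23C(=O)OC(O)C3)[C@@H]1C | intermediate
36 | hydroxy lactol: 7α-OH, 12-oxo, C11H2, spiro 15-hydroxy-16,15-lactone (C15 epimers) | O[C@@H]1C[C@@]23COC(=O)C2=CC[C@@H]2[C@@H]3[C@@](C)(CC(=O)[C@]23C(=O)OC(O)C3)[C@@H]1C | intermediate
37 | diacetate: 7α-OAc, 15-OAc (C15 epimers) | CC(=O)O[C@@H]1C[C@@]23COC(=O)C2=CC[C@@H]2[C@@H]3[C@@](C)(CC(=O)[C@]23C(=O)OC(OC(C)=O)C3)[C@@H]1C | intermediate
38 | 15-phenylseleno lactone, 7α-OAc (C15 epimers) | CC(=O)O[C@@H]1C[C@@]23COC(=O)C2=CC[C@@H]2[C@@H]3[C@@](C)(CC(=O)[C@]23C(=O)OC([Se]c4ccccc4)C3)[C@@H]1C | intermediate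
39 | selenoxide of 38 | CC(=O)O[C@@H]1C[C@@]23COC(=O)C2=CC[C@@H]2[C@@H]3[C@@](C)(CC(=O)[C@]23C(=O)OC([Se](=O)c4ccccc4)C3)[C@@H]1C | intermediate
40 | enol lactone: C14=C15 in ring E (3,3-disubstituted furan-2(3H)-one), 7α-OAc | CC(=O)O[C@@H]1C[C@@]23COC(=O)C2=CC[C@@H]2[C@@H]3[C@@](C)(CC(=O)[C@]23C(=O)OC=C3)[C@@H]1C | intermediate
41 | CNP0308057.1: 7α-acetoxy-12-oxo-14,15-epoxy-1,13-cycloclerod-3-ene-18,19:16,15-diolide, oxirane syn to C12 | CC(=O)O[C@@H]1C[C@@]23COC(=O)C2=CC[C@@H]2[C@@H]3[C@@](C)(CC(=O)[C@]23C(=O)O[C@H]2O[C@H]23)[C@@H]1C | target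

Total step count: 24 (22 in the main chain, 2 for malonate 32). Longest linear sequence: 22 steps (steps 1–17 and 20–24).

Steps most likely to fail

Step 20. The intermolecular 1,6-addition may stall, because the malonate is a tertiary nucleophile and must take the β-face trajectory that leaves the new bond equatorial, or it may revert by retro-Michael reaction once strong base is present; the Dieckmann step may also pick the other diastereotopic ester. The fallback separates the two events and makes the first one irreversible under Lewis acid. It sets out from 27 and 32: 32 would be converted with TMSOTf/Et3N into its trimethylsilyl ketene acetal F1, which would be added to 27 under TBSOTf catalysis at −78 °C (vinylogous Mukaiyama–Michael addition). Aqueous work-up would give adduct 33 as an isolated compound, and a separate Dieckmann condensation (LiHMDS, THF, −78 °C) would return to the route at 34.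

Step 21. Four acid-labile groups are unmasked at once, and the C16 carboxyl could be lost as CO2 if it is freed before C15 traps it. The fallback stages the unmasking so that C16 is set free under neutral conditions while C12 is still tied up as the enolised C11 β-keto ester. It sets out from 34: PPTS in wet acetone would hydrolyse only the acetal to aldehyde F2. Hydrogenolysis of the PMB ester (H2, Pd/C, EtOAc, short contact) would let the acid close onto the aldehyde as lactol tert-butyl ester F3. Aqueous TFA with warming would then remove the tert-butyl ester (with decarboxylation) and the MOM ether and come back at 36.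

Step 24. Epoxidation of enol lactone 40 may show poor facial selectivity or prefer the face towards C1/C2, and the acyloxy epoxide may not survive the selenium by-products. The fallback delivers the oxirane to the face opposite to the one the electrophile prefers. It sets out from 38: H2O2/pyridine would give 40 as an isolated compound. NBS in wet THF would form trans-bromohydrin F4 (bromine on C14 on the face towards C1, lactol hydroxyl on C15 on the C12 side), and Ag2O in CH2Cl2 would close the oxirane with inversion at C14 and return to 41.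

Further compounds
F1 | step 20 | trimethylsilyl ketene acetal of malonate 32 | COC(OC)CC(C(=O)OCc1ccc(OC)cc1)=C(O[Si](C)(C)C)OCc1ccc(OC)cc1
F2 | step 21 | C15 aldehyde of 34 (PMB ester, tert-butyl ester and MOM ether retained) | COCO[C@@H]1C[C@@]23COC(=O)C2=CC[C@@H]2[C@@H]3[C@@](C)(C(C(=O)OC(C)(C)C)C(=O)[C@@]2(C(=O)OCc2ccc(OC)cc2)CC=O)[C@@H]1C
F3 | step 21 | spiro 15-hydroxy-16,15-lactone with 11-CO2tBu and 7α-OMOM | COCO[C@@H]1C[C@@]23COC(=O)C2=CC[C@@H]2[C@@H]3[C@@](C)(C(C(=O)OC(C)(C)C)C(=O)[C@]23C(=O)OC(O)C3)[C@@H]1C
F4 | step 24 | trans-bromohydrin of 40 (14-bromo on the face towards C1, 15-hydroxy on the C12 side) | CC(=O)O[C@@H]1C[C@@]23COC(=O)C2=CC[C@@H]2[C@@H]3[C@@](C)(CC(=O)[C@]23C(=O)O[C@@H](O)[C@@H]3Br)[C@@H]1C
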